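## The problem

Target 14 is a 1,2-dihydronaphthalene: a catechol ring (ring A) fused to a partly saturated ring B that carries a 4-hydroxyphenyl group on C1 and 2,4-dihydroxybenzoyl groups on C2 and C3. The C3=C4 double bond is conjugated with ring A and with the C3 ketone. There are two stereocentres, C1 (R) and C2 (S), with the aryl and aroyl groups trans. C2 is alpha to a ketone and allylic, so it can equilibrate and should settle trans to the C1 aryl group. C1 is doubly benzylic, has no such handle and must be set absolutely; it can then control C2, not the reverse. The stereocentres survive only while the double bond stays at C3=C4: a shift to C2=C3 erases C2 and makes the C1 hydrogen vinylogously acidic. The seven phenols (one catechol, two resorcinols, one phenol) are oxidation-prone, and the 2-hydroxyaroyl group on C3 forms with C4 a hydroxy-enone that can cyclise, so the oxygens must stay protected until the last step. The enabling feature is that C1 and C2 are the beta and alpha carbons of the C2 aryl ketone, while C3 bears an acyl group and is joined through the benzylic C4 to ring A. C3 can therefore enter as the more electrophilic carbonyl of a 1,2-diketone, so that aryl delivery to C1 leaves an enolate at C2 placed to close ring B on C3.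

## Retrosynthesis

**14 from 13.** The seven O–methyl bonds are cut last. Methyl ethers are chosen because all four building blocks are sold in this form and because they pass through Grignard, palladium, aqueous rhodium and dehydration chemistry unchanged. The price is one Lewis acid deprotection, which heptamethyl ether 13 has to tolerate.

**13 from 11.** The C3=C4 bond is traced to the C3 tertiary alcohol and a C4 hydrogen of hydroxytetralin 11. Loss of water through the C2 enolate would be the natural course for a beta-hydroxy ketone and would place the alkene at C2=C3. The forward step must therefore be a syn elimination through sulfamate 12: in 11 the hydroxyl is cis to the C2 aroyl group, hence trans to the C2 hydrogen, and only C4 offers a hydrogen on the same face.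

**11 from 9 and 10.** The C1–aryl and C2–C3 bonds are cut together. This cut is preferred to a Diels–Alder or Friedel–Crafts opening of ring B because it removes one ring, two skeletal bonds and all three stereocentres at once and leaves an acyclic, achiral enone–dione 9 and commercial boronic acid 10. The forward reaction must set C1 by the ligand, relay it to C2 and C3 through a cyclic aldol transition state, and let the enolate close faster than it is protonated.

**9 from 8.** The two adjacent carbonyl groups are traced to the alkyne of 8. A benzylic 1,2-diketone tautomerises easily to a conjugated enol that is no aldol acceptor, so the dione is unveiled in the last step before the cascade and under base-free conditions. No basic or hot step follows it.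

**8 from 4 and 7.** The aryl–vinyl bond is cut by a Heck disconnection. Aryl bromide 4 and vinyl ketone 7 are simpler than any aldehyde-based enone synthesis would allow, because the aldehyde oxidation level on ring A is not needed elsewhere. Vinyl ketone 7 comes from acetophenone 5 by methylenation through Mannich base 6.

**4 from 1 and 2.** The C4–alkyne bond is cut to benzylic bromide 2 and alkyne 1 (as Grignard reagent 3). The benzylic C–Br bond reacts selectively in the presence of the aryl bromide, which is kept for the Heck step.

## Roads not taken

**Alternative 1: furan–alkyne Diels–Alder construction of ring A.**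
- **Cut:** the ring A bonds C4a–C8a and C5–C6.
- **Forward key step:** the furan–enyne A2 undergoes intramolecular [4+2] cycloaddition, closing rings B and A together, and the oxygen bridge opens to give the 6-hydroxy-7-methoxy dihydronaphthalene A1, which would be demethylated to 14.
- **Merits:** the C3=C4 bond is present before cyclisation, so no dehydration has to be steered, and no enolisable dione is handled. In these two respects this road is better than the chosen one.
- **Weak points:** A2 must already hold C1 and C2 in an open chain, where C2 is alpha to a ketone and has no ring to bias its equilibration. The electron-rich methoxyfuran is acid-labile and its cycloadditions are reversible. Ring A, which can be bought, is built from scratch.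
- **Comparison:** the chosen plan sets against the cleaner alkene placement a commercial ring A and one catalytic step that makes both ring B bonds and all stereocentres from an achiral precursor.

**Alternative 2: ring expansion of a cyclopropane-fused indane.**
- **Cut:** no skeletal bond of the target is cut; the C2–C4 bond is added backwards to give the cyclopropane-fused indane A4.
- **Forward key step:** Sc(OTf)3 opens the C2–C4 bond to a C4 benzylic cation (stabilised by the para methoxy group on C7) and a C2 enolate. Loss of the C3 proton gives the heptamethyl ether A3, which is the same compound as 13.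
- **Merits:** the alkene position is dictated by the cation site, and the route reaches 13 without a beta-hydroxy ketone. This is a safer endgame than step 6 of the chosen plan.
- **Weak points:** the key step forms no carbon–carbon bond of the skeleton. The whole difficulty moves into A4, a strained tricycle with four contiguous stereocentres, one of them quaternary, whose enantioselective synthesis would be longer than the entire chosen route. The cation could also be captured by the electron-rich aroyl rings.
- **Comparison:** the chosen plan sets convergence and step count against the safer alkene placement.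

**Alternative 3: photoenolisation Diels–Alder reaction.**
- **Cut:** the C1–C2 and C3–C4 bonds.
- **Forward key step:** irradiation of benzylbenzaldehyde A6 gives a hydroxy-o-quinodimethane that adds to diaroylethylene A7, giving the 4-hydroxytetralin A5.
- **Merits:** two simple components give both ring bonds in one step. In A5 the hydroxyl sits on C4, beta to the C3 ketone, so base-induced loss of water can only give C3=C4 and leads directly to 13. The relative configuration at C2 and C3 does not matter, since C3 becomes planar and C2 equilibrates. In step count and in the security of the dehydration this road is better than the chosen one.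
- **Weak points:** C1, the only centre that counts, arises from a planar diene terminus with no control element. An enantioselective version with an aryl-substituted photoenol would have to be developed. A7 absorbs light and isomerises.
- **Comparison:** for racemic material this would be the plan of choice. For the single enantiomer the chosen plan sets its ligand-controlled C1 against the shorter count, and accepts the more delicate dehydration.

Key step: step 5

Assumption: [Rh(OH)((S)-BINAP)]2 is taken to deliver the aryl group to the alpha-si face of the E-enone, by analogy with other E-configured acyclic acceptors; this face gives 1R, and if the first run showed the opposite sense the (R)-ligand would be used with nothing else changed.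

## Route

Step 1
Reactants: 1 1-ethynyl-2,4-dimethoxybenzene; 2 1-bromo-2-(bromomethyl)-4,5-dimethoxybenzene
Product: 4 1-bromo-2-[3-(2,4-dimethoxyphenyl)prop-2-yn-1-yl]-4,5-dimethoxybenzene, via [(2,4-dimethoxyphenyl)ethynyl]magnesium bromide 3 (not isolated)
Conditions: EtMgBr, THF, 0 °C to rt; then 2, CuBr·SMe2 (10 mol%), THF, 45 °C
Reagents that add atoms: none
Why: Deprotonation of the terminal alkyne gives 3, and copper-catalysed sp–sp3 coupling of this alkynyl Grignard reagent with the benzylic bromide forms the C4–alkyne bond; the aryl C–Br bond does not react under these conditions.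

Step 2
Reactants: 5 1-(2,4-dimethoxyphenyl)ethan-1-one
Product: 7 1-(2,4-dimethoxyphenyl)prop-2-en-1-one, via 3-[di(propan-2-yl)amino]-1-(2,4-dimethoxyphenyl)propan-1-one 6 (not isolated)
Conditions: (CH2O)n, i-Pr2NH·CF3CO2H, CF3CO2H (cat.), THF, reflux
Reagents that add atoms: paraformaldehyde (as formaldehyde), C=O
Why: Direct alpha-methylenation of a methyl ketone: a Mannich reaction gives 6, which loses the bulky amine by beta-elimination in the same flask; 7 is stabilised with a trace of BHT and used at once because aryl vinyl ketones polymerise.

Step 3
Reactants: 4 1-bromo-2-[3-(2,4-dimethoxyphenyl)prop-2-yn-1-yl]-4,5-dimethoxybenzene; 7 1-(2,4-dimethoxyphenyl)prop-2-en-1-one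
Product: 8 (E)-1-(2,4-dimethoxyphenyl)-3-{2-[3-(2,4-dimethoxyphenyl)prop-2-yn-1-yl]-4,5-dimethoxyphenyl}prop-2-en-1-one
Conditions: Pd2(dba)3 (1.5 mol%), [HP(t-Bu)3]BF4 (6 mol%), Cy2NMe, dioxane, 40 °C
Reagents that add atoms: none
Why: Mizoroki–Heck reaction: zerovalent palladium with the bulky electron-rich phosphine inserts into the hindered aryl bromide near room temperature, and syn insertion of the vinyl ketone followed by syn beta-hydride elimination gives the E-enone; the mild amine and low temperature should leave the 1,3-diarylpropyne unit unisomerised, and the activated vinyl ketone should insert faster than the internal alkyne.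

Step 4
Reactants: 8 (E)-1-(2,4-dimethoxyphenyl)-3-{2-[3-(2,4-dimethoxyphenyl)prop-2-yn-1-yl]-4,5-dimethoxyphenyl}prop-2-en-1-one
Product: 9 1-(2,4-dimethoxyphenyl)-3-{2-[(E)-3-(2,4-dimethoxyphenyl)-3-oxoprop-1-en-1-yl]-4,5-dimethoxyphenyl}propane-1,2-dione
Conditions: PdBr2 (5 mol%), CuBr2 (10 mol%), O2 (1 atm), dioxane/H2O, 60 °C
Reagents that add atoms: dioxygen, O=O; water, O
Why: Wacker-type oxidation of an internal alkyne to the 1,2-diketone with dioxygen as terminal oxidant; no base is present, so the benzylic diketone should be obtained as its keto tautomer, and the electron-poor enone and the methoxyarenes are not substrates; 9 is filtered quickly through neutral silica and used directly.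

Step 5
Reactants: 9 1-(2,4-dimethoxyphenyl)-3-{2-[(E)-3-(2,4-dimethoxyphenyl)-3-oxoprop-1-en-1-yl]-4,5-dimethoxyphenyl}propane-1,2-dione; 10 (4-methoxyphenyl)boronic acid
Product: 11 [(1R,2S,3R)-3-hydroxy-6,7-dimethoxy-1-(4-methoxyphenyl)-1,2,3,4-tetrahydronaphthalene-2,3-diyl]bis[(2,4-dimethoxyphenyl)methanone]
Conditions: [Rh(OH)((S)-BINAP)]2 (2.5 mol%), 10 (2.5 equiv), dioxane/H2O (20:1), 50 °C
Reagents that add atoms: (4-methoxyphenyl)boronic acid, COc1ccc(B(O)O)cc1
Why: The aryl group passes from boron to the hydroxo complex of monovalent rhodium, the aryl–rhodium species inserts the E-enone of 9 in a syn fashion so that the aryl carbon bonds to C1, and the resulting oxa-allyl rhodium (Z)-enolate at C2 adds to the C3 carbonyl before water protonates it; hydrolysis of the rhodium aldolate returns the hydroxo complex. The closest known reaction type is the rhodium-catalysed tandem conjugate addition–aldol cyclisation of arylboronic acids with enones that carry a tethered ketone or dione. Ring B closes by a 6-exo-trig (enolexo) aldol addition through a chair-like Zimmerman–Traxler transition state in which rhodium bridges the enolate and ketone oxygens. C1 is controlled by the ligand, which exposes the alpha-si face of the enone and so gives 1R. C2 and C3 are controlled by the transition state: the (Z)-enolate and the rhodium bridge place the new C3 hydroxyl cis to the C2 aroyl group, and the C1 aryl group takes the equatorial site trans to the C2 aroyl group, hence 2S,3R. Three selectivities are needed: the C3 carbonyl over its aryl-conjugated neighbour (six- against seven-membered ring, and the aryl ketone is deactivated by conjugation and its ortho methoxy group); insertion of the enone over direct aryl transfer to the dione (favoured with this bisphosphine complex at moderate temperature); and ring closure over protonation of the enolate, which is secured by the intramolecular, doubly activated acceptor, the small amount of water and the absence of added base, so that 9 stays in its diketo form.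

Step 6
Reactants: 11 [(1R,2S,3R)-3-hydroxy-6,7-dimethoxy-1-(4-methoxyphenyl)-1,2,3,4-tetrahydronaphthalene-2,3-diyl]bis[(2,4-dimethoxyphenyl)methanone]
Product: 13 [(1R,2S)-6,7-dimethoxy-1-(4-methoxyphenyl)-1,2-dihydronaphthalene-2,3-diyl]bis[(2,4-dimethoxyphenyl)methanone], via methyl N-({[(1R,2S,3R)-2,3-bis(2,4-dimethoxybenzoyl)-6,7-dimethoxy-1-(4-methoxyphenyl)-1,2,3,4-tetrahydronaphthalen-3-yl]oxy}sulfonyl)carbamate 12 (not isolated)
Conditions: Burgess reagent (MeO2CN–SO2NEt3 inner salt, 3 equiv), toluene, 70 °C
Reagents that add atoms: none
Why: Burgess dehydration: the tertiary alcohol is converted into sulfamate 12, which fragments by a thermal syn elimination through a six-membered transition state; in 11 the hydroxyl is trans to the C2 hydrogen, so the only hydrogen on its face is on C4 and the double bond must form as C3=C4; the neutral, non-ionising conditions avoid retro-aldol opening and leave C1 and C2 untouched.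

Step 7
Reactants: 13 [(1R,2S)-6,7-dimethoxy-1-(4-methoxyphenyl)-1,2-dihydronaphthalene-2,3-diyl]bis[(2,4-dimethoxyphenyl)methanone]
Product: 14 [(1R,2S)-6,7-dihydroxy-1-(4-hydroxyphenyl)-1,2-dihydronaphthalene-2,3-diyl]bis[(2,4-dihydroxyphenyl)methanone]
Conditions: BBr3 (20 equiv), CH2Cl2, −78 °C to rt; then MeOH, H2O, 0 °C, under argon
Reagents that add atoms: none
Why: Lewis acid cleavage of aryl methyl ethers with BBr3; the two methoxy groups ortho to the ketones should go first through chelation, and the resulting boron chelates keep these oxygens from adding to the enone; no bond to a stereocentre is broken, and trans is the stable arrangement at the enolisable C2.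

## Compound list

1 | 1-ethynyl-2,4-dimethoxybenzene | C#Cc1ccc(OC)cc1OC | starting material
2 | 1-bromo-2-(bromomethyl)-4,5-dimethoxybenzene | COc1cc(Br)c(CBr)cc1OC | starting material
3 | [(2,4-dimethoxyphenyl)ethynyl]magnesium bromide | COc1ccc(C#C[Mg]Br)c(OC)c1 | intermediate
4 | 1-bromo-2-[3-(2,4-dimethoxyphenyl)prop-2-yn-1-yl]-4,5-dimethoxybenzene | COc1ccc(C#CCc2cc(OC)c(OC)cc2Br)c(OC)c1 | intermediate
5 | 1-(2,4-dimethoxyphenyl)ethan-1-one | CC(=O)c1ccc(OC)cc1OC | starting material
6 | 3-[di(propan-2-yl)amino]-1-(2,4-dimethoxyphenyl)propan-1-one | CC(C)N(CCC(=O)c1ccc(OC)cc1OC)C(C)C | intermediate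
7 | 1-(2,4-dimethoxyphenyl)prop-2-en-1-one | C=CC(=O)c1ccc(OC)cc1OC | intermediate
8 | (E)-1-(2,4-dimethoxyphenyl)-3-{2-[3-(2,4-dimethoxyphenyl)prop-2-yn-1-yl]-4,5-dimethoxyphenyl}prop-2-en-1-one | O=C(/C=C/c1cc(OC)c(OC)cc1CC#Cc1ccc(OC)cc1OC)c1ccc(OC)cc1OC | intermediate
9 | 1-(2,4-dimethoxyphenyl)-3-{2-[(E)-3-(2,4-dimethoxyphenyl)-3-oxoprop-1-en-1-yl]-4,5-dimethoxyphenyl}propane-1,2-dione | O=C(/C=C/c1cc(OC)c(OC)cc1CC(=O)C(=O)c1ccc(OC)cc1OC)c1ccc(OC)cc1OC | intermediate
10 | (4-methoxyphenyl)boronic acid | COc1ccc(B(O)O)cc1 | starting material
11 | [(1R,2S,3R)-3-hydroxy-6,7-dimethoxy-1-(4-methoxyphenyl)-1,2,3,4-tetrahydronaphthalene-2,3-diyl]bis[(2,4-dimethoxyphenyl)methanone] | O=C(c1ccc(OC)cc1OC)[C@@]1(O)Cc2cc(OC)c(OC)cc2[C@@H](c2ccc(OC)cc2)[C@@H]1C(=O)c1ccc(OC)cc1OC | intermediate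
12 | methyl N-({[(1R,2S,3R)-2,3-bis(2,4-dimethoxybenzoyl)-6,7-dimethoxy-1-(4-methoxyphenyl)-1,2,3,4-tetrahydronaphthalen-3-yl]oxy}sulfonyl)carbamate | O=C(c1ccc(OC)cc1OC)[C@@]1(OS(=O)(=O)NC(=O)OC)Cc2cc(OC)c(OC)cc2[C@@H](c2ccc(OC)cc2)[C@@H]1C(=O)c1ccc(OC)cc1OC | intermediate
13 | [(1R,2S)-6,7-dimethoxy-1-(4-methoxyphenyl)-1,2-dihydronaphthalene-2,3-diyl]bis[(2,4-dimethoxyphenyl)methanone] | O=C(C1=Cc2cc(OC)c(OC)cc2[C@@H](c2ccc(OC)cc2)[C@@H]1C(=O)c1ccc(OC)cc1OC)c1ccc(OC)cc1OC | intermediate
14 | [(1R,2S)-6,7-dihydroxy-1-(4-hydroxyphenyl)-1,2-dihydronaphthalene-2,3-diyl]bis[(2,4-dihydroxyphenyl)methanone] (CNP0195549.2) | O=C(C1=Cc2cc(O)c(O)cc2[C@@H](c2ccc(O)cc2)[C@@H]1C(=O)c1ccc(O)cc1O)c1ccc(O)cc1O | target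

## Step count and risk

Total: 7 steps. Longest linear sequence: 6 steps (steps 1, 3, 4, 5, 6, 7).

**Step 5 (key step).** The most likely failure is protonation of the rhodium enolate before ring closure. The benzylic diketone of 9 can tautomerise to its conjugated enol, which is no aldol acceptor, offers an acidic proton and can bind rhodium as a chelate. Direct aryl transfer to the activated C3 carbonyl is a second leak. The fallback sets out from 9 and returns at 11. The aryl donor is changed to 9-(4-methoxyphenyl)-9-borabicyclo[3.3.1]nonane F1, made from 4-methoxyphenylmagnesium bromide and 9-methoxy-9-borabicyclo[3.3.1]nonane. With [Rh(OMe)(cod)]2 and (S)-BINAP in dry toluene at 80 °C, the conjugate arylation has no proton source. The enolate is handed to boron as the (Z)-boron enolate F2, which closes onto C3 through the same cyclic transition state. Aqueous work-up of the boron aldolate gives 11.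

**Step 4.** The likely failures are over-oxidation at the activated methylene between ring A and the new dione, ring bromination of a methoxyarene by CuBr2, and tautomerisation during isolation. The fallback sets out from 4 and returns at 9. The alkyne of 4 is oxidised before any enone is present, with KMnO4 buffered by NaHCO3 and MgSO4 in aqueous acetone, to 3-(2-bromo-4,5-dimethoxyphenyl)-1-(2,4-dimethoxyphenyl)propane-1,2-dione F3. The enone is then attached without base by Stille coupling (Pd(PPh3)4, CuI, DMF, 60 °C) with (E)-1-(2,4-dimethoxyphenyl)-3-(tributylstannyl)prop-2-en-1-one F4, itself made by palladium-catalysed acylation of (E)-1,2-bis(tributylstannyl)ethene with 2,4-dimethoxybenzoyl chloride.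

**Step 6.** The likely failures are that the hindered, hydrogen-bonded tertiary alcohol does not form the sulfamate, or that ring B opens by retro-aldol cleavage on heating. The fallback sets out from 11 and returns at 13. The alcohol is activated through its alkoxide at low temperature (KN(SiMe3)2, CS2, THF, −78 °C, then MeI) as the S-methyl xanthate O-[(1R,2S,3R)-2,3-bis(2,4-dimethoxybenzoyl)-6,7-dimethoxy-1-(4-methoxyphenyl)-1,2,3,4-tetrahydronaphthalen-3-yl] S-methyl carbonodithioate F5. Its Chugaev elimination in hot toluene is again a syn process and can only use a C4 hydrogen.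

**Step 7.** The likely failures are incomplete cleavage of the seven ethers to a mixture that cannot be separated, acid-promoted addition of a freed 2-hydroxyaroyl oxygen to C4 on long exposure, and air oxidation of the catechol on purification. The fallback sets out from 13 and returns at 14, in stages:
- BCl3 (CH2Cl2, −78 to 0 °C) removes only the two chelation-activated ortho ethers, giving [(1R,2S)-6,7-dimethoxy-1-(4-methoxyphenyl)-1,2-dihydronaphthalene-2,3-diyl]bis[(2-hydroxy-4-methoxyphenyl)methanone] F6.
- A shorter BBr3 treatment cleaves the remaining five ethers.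
- The crude heptaphenol is acetylated (Ac2O, pyridine) to the heptaacetate of 14, F7, which is stable to air and can be chromatographed.
- Mild methanolysis (NH4OAc, aqueous MeOH) releases 14.

## Further compounds

F1 | step 5 | 9-(4-methoxyphenyl)-9-borabicyclo[3.3.1]nonane | COc1ccc(B2C3CCCC2CCC3)cc1
F2 | step 5 | (Z)-9-borabicyclo[3.3.1]nonan-9-yl enolate of the (R)-conjugate adduct of 9 (not isolated) | COc1ccc([C@@H](/C=C(\OB2C3CCCC2CCC3)c2ccc(OC)cc2OC)c2cc(OC)c(OC)cc2CC(=O)C(=O)c2ccc(OC)cc2OC)cc1
F3 | step 4 | 3-(2-bromo-4,5-dimethoxyphenyl)-1-(2,4-dimethoxyphenyl)propane-1,2-dione | O=C(Cc1cc(OC)c(OC)cc1Br)C(=O)c1ccc(OC)cc1OC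
F4 | step 4 | (E)-1-(2,4-dimethoxyphenyl)-3-(tributylstannyl)prop-2-en-1-one | CCCC[Sn](CCCC)(CCCC)/C=C/C(=O)c1ccc(OC)cc1OC
F5 | step 6 | O-[(1R,2S,3R)-2,3-bis(2,4-dimethoxybenzoyl)-6,7-dimethoxy-1-(4-methoxyphenyl)-1,2,3,4-tetrahydronaphthalen-3-yl] S-methyl carbonodithioate | O=C(c1ccc(OC)cc1OC)[C@@]1(OC(=S)SC)Cc2cc(OC)c(OC)cc2[C@@H](c2ccc(OC)cc2)[C@@H]1C(=O)c1ccc(OC)cc1OC
F6 | step 7 | [(1R,2S)-6,7-dimethoxy-1-(4-methoxyphenyl)-1,2-dihydronaphthalene-2,3-diyl]bis[(2-hydroxy-4-methoxyphenyl)methanone] | O=C(C1=Cc2cc(OC)c(OC)cc2[C@@H](c2ccc(OC)cc2)[C@@H]1C(=O)c1ccc(OC)cc1O)c1ccc(OC)cc1O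
F7 | step 7 | heptaacetate of 14 | O=C(C1=Cc2cc(OC(C)=O)c(OC(C)=O)cc2[C@@H](c2ccc(OC(C)=O)cc2)[C@@H]1C(=O)c1ccc(OC(C)=O)cc1OC(C)=O)c1ccc(OC(C)=O)cc1OC(C)=O
A1 | alternative 1 | 6-hydroxy-7-methoxy dihydronaphthalene (hexamethyl ether of 14 with free C6 phenol) | O=C(C1=Cc2cc(O)c(OC)cc2[C@@H](c2ccc(OC)cc2)[C@@H]1C(=O)c1ccc(OC)cc1OC)c1ccc(OC)cc1OC
A2 | alternative 1 | furan–enyne: 4-methoxyfuran-2-yl group on C1, C1–C2–C3=C4 chain with both aroyl groups, terminal alkyne on C4 | C#C/C=C(\[C@@H](C(=O)c1ccc(OC)cc1OC)[C@H](c1ccc(OC)cc1)c1cc(OC)co1)C(=O)c1ccc(OC)cc1OC
A3 | alternative 2 | heptamethyl ether of 14 (identical with 13) | O=C(C1=Cc2cc(OC)c(OC)cc2[C@@H](c2ccc(OC)cc2)[C@@H]1C(=O)c1ccc(OC)cc1OC)c1ccc(OC)cc1OC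
A4 | alternative 2 | cyclopropane-fused indane (1,1a,6,6a-tetrahydrocyclopropa[a]indene) with aroyl groups on C2 and C3 and the 4-methoxyphenyl group on C1 (target numbering) | O=C(c1ccc(OC)cc1OC)[C@@H]1[C@H]2c3cc(OC)c(OC)cc3[C@@H](c3ccc(OC)cc3)[C@@]12C(=O)c1ccc(OC)cc1OC
A5 | alternative 3 | 1-aryl-2,3-diaroyl-4-hydroxytetralin, heptamethyl ether | O=C(c1ccc(OC)cc1OC)[C@H]1[C@@H](O)c2cc(OC)c(OC)cc2[C@@H](c2ccc(OC)cc2)[C@@H]1C(=O)c1ccc(OC)cc1OC
A6 | alternative 3 | 4,5-dimethoxy-2-(4-methoxybenzyl)benzaldehyde | COc1ccc(Cc2cc(OC)c(OC)cc2C=O)cc1
A7 | alternative 3 | (E)-1,4-bis(2,4-dimethoxyphenyl)but-2-ene-1,4-dione | O=C(/C=C/C(=O)c1ccc(OC)cc1OC)c1ccc(OC)cc1OC
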